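## Structural features

Maackiaflavanone A (19) is a flavanone: a benzene ring A is fused to the dihydropyranone ring C (O1, C2, C3, C4, C4a, C8a), and ring B is attached at C2 through C1'. Ring B is itself the benzo ring of a 2,2-dimethyl-2H-chromene, the pyran being fused through the C4' oxygen and C5', and it carries a free hydroxyl at C2', ortho to the point of attachment. Ring A is fully and unsymmetrically substituted: a hydroxyl at C5 chelated to the C4 ketone, a methoxy group at C7 and a prenyl chain at C8, directly beside C8a–O1. The only stereocentre is C2 (S); it is benzylic, oxygen-bearing and β to the ketone, has no neighbouring stereocentre to relay from, and is lost by ring opening to the 2'-hydroxychalcone under base or strong acid. The prenyl and chromene double bonds exclude hydrogenation and strong acid, and the electron-rich phenols are sensitive to oxidants. The real difficulty is twofold: absolute control at an isolated, labile C2, and the regiochemical question of which ring A oxygen becomes O1 (8-prenyl and not 6-prenyl). The key step uses the fact that O1–C8a–C4a–C4 of ring C is the oxadiene of an o-quinone methide latent in a ring A salicylaldehyde, whose formyl carbon is C4 already bearing oxygen, while C2–C3 with ring B is a styrene, so that ring C is the (4+2) adduct across O1–C2 and C3–C4.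

## Logic of the disconnections

19 ⇒ 18. The two O–Si bonds on the C5 and C2' oxygens are cut last. Free phenols cannot pass through the ring-forming step: a free C5 oxygen would offer a second, regioisomeric o-quinone methide, and a free C2' oxygen would bridge to C4. The skeleton is not simplified, but the final operation becomes a neutral unmasking. The forward step must be non-basic, so that ring C cannot open and C2 is kept.

18 ⇒ 16. The C4 carbonyl is traced back to a C4–H/C4–OCH3 benzylic ether. This is the oxidation pattern the cycloaddition delivers, and it means no ketone (and no chalcone equilibrium) is carried through the acid-catalysed step. The C4 stereocentre becomes irrelevant. The forward step needs an oxidant that removes hydride from C4 only, not from C2–H or the prenyl CH2.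

16 ⇒ 5 + 12 + 13. O1–C2 and C3–C4 are cut. These are the two bonds formed when the oxadiene O1=C8a–C4a=C4 meets a two-carbon partner. The cut removes ring C and the stereocentre at once and divides the molecule into two aromatic halves of similar size, with 13 as the source of the C4 methoxy group. The forward step must take the vinyl group of 12 in preference to its chromene alkene and the prenyl alkene of 5, join the CH2 terminus to C4, and distinguish the faces at C2 under catalyst control. The oxygen of 5 that becomes O1 must be the only free one.

5 ⇒ 4 ⇒ 3 ⇒ 1 + 2. The O–Si bond, then the O–CH3 bond, then the aryl–CH2 bond of the prenyl chain are cut. All three groups can be placed on symmetrical 1 in an order where each step has an intrinsic bias. The gain is a commercial trihydroxybenzaldehyde reached in three steps. The demands are C- over O-alkylation, methylation of the para oxygen only, and silylation of the ortho oxygen remote from the prenyl chain.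

12 ⇒ 11 ⇒ 10 ⇒ 9 ⇒ 6 + 7. The C=CH2 bond, the O–Si bond and the aryl–CHO bond are cut, then the pyran ring at its aryl–C4 and O1–C2 bonds. The formyl group is introduced after the pyran because annulation of an already formylated resorcinol would be expected to go to the carbon between the two oxygens and give the angular isomer. The gain is two commodity chemicals. The demands are single annulation at C4 of 6 and formylation at the unhindered carbon ortho to the hydroxyl.

## Other disconnections considered

Alternative 1: Ring A is built last, across C5–C6, C7–C8 and C4a–C5, on a preformed ring C.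
- Forward step: the acid chloride A1, a (2S)-2-aryl-2,3-dihydro-4H-pyran-4-one with the acyl chloride side chain on C8a, would be dehydrochlorinated with Et3N to the vinylketene A2, whose vinyl unit is the C8a=C4a enol ether bond. (2+2) addition of methoxyacetylene A3 to the ketene, four-electron ring opening, six-electron ring closure onto C4a and tautomerisation would give the phenol A4, the 2'-O-MOM ether of 19.
- In favour: the ring A pattern is dictated by the mechanism (hydroxyl from the ketene carbonyl at C5, methoxy from the alkyne at C7, prenyl from the ketene α-carbon at C8). No phloroglucinol has to be differentiated and the 5-hydroxyl appears free. On regiochemistry this is better than the chosen plan, which depends on a selective silylation. C2 would come from an established catalytic asymmetric hetero-Diels–Alder construction of the dihydropyranone, so on stereochemical precedent it is also ahead of step 8.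
- Against: A1 needs a functionalised dihydropyranone, α-prenylation and acid chloride formation beside an acid-sensitive MOM ether and chromene. The C2–O1 bond of a dihydropyranone with an electron-rich aryl group is open to amine-induced β-elimination and reclosure, so heating with Et3N endangers C2 before ring A is aromatic. A3 is volatile and poorly available. The final MOM removal needs acid in the presence of the prenyl chain, the chromene and C2.
- Comparison: the pericyclic cascade is at least as secure mechanistically as the cycloaddition chosen here. The construction is linear (ring B, then ring C, then ring A) and is estimated to be several steps longer than ten.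

Alternative 2: Ring C is cut at C4a–C4, C4–C3 and O1–C2, leading to the iodophenol A5, carbon monoxide A6 and the arylacetylene A7.
- Forward step: with PdCl2(PPh3)2 and Et2NH under A6, oxidative addition into the C–I bond, CO insertion, alkynylation of the acylpalladium species and amine-mediated 6-endo addition of the phenol would give the flavone A8 in one operation.
- In favour: three bonds are formed convergently by a reaction type with broad precedent and no stereochemical demand. As a bond construction it is more reliable than step 8. A7 would come in one step from an aldehyde of the type of 11, so the ring B partner costs the same.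
- Against: A8 is flat. C2 would have to be made afterwards by enantioselective 1,4-reduction of the C2=C3 bond of a hindered 2-arylchromone without touching the prenyl and chromene double bonds or the ketone. Asymmetric hydrogenation is excluded by those alkenes, and hydride conjugate reduction of so electron-rich a substrate has no close precedent. The unprecedented step is thus moved to the end, where failure costs most. 5-exo closure to an aurone is the usual side path. A5 needs the same oxygen differentiation as 5 plus a regioselective iodination, and two MOM ethers must be removed with acid.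
- Comparison: better than the chosen plan on the ring-forming mechanism, worse on stereochemistry, comparable or slightly longer in steps.

Alternative 3: Only O1–C8a is cut.
- Forward step: the open-chain (S)-benzylic alcohol A9, with a triflate on C8a and a silyloxy group on C4, would be closed with Pd(OAc)2, 2-(di-tert-butylphosphino)-1,1'-binaphthyl and Cs2CO3 by intramolecular aryl etherification to the flavan-4-ol silyl ether A10.
- In favour: C2 would be set beforehand in an acyclic precursor by a standard asymmetric carbonyl reduction or aldol reaction, and carried through with retention because its C–O bond is not broken. This is the most secure stereochemical plan of the four and better than step 8 in that respect. C4 is a protected alcohol, so the ketone would come from a routine alcohol oxidation; this too is better than the DDQ step of the chosen route.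
- Against: the aryl triflate is electron-rich and flanked by the prenyl chain and the side chain, which slows oxidative addition and C–O reductive elimination. A secondary alkoxide with a β-hydrogen on palladium is prone to β-hydride elimination, and Cs2CO3 may cleave the triflate. A9 needs three differently substituted oxygens on ring A beside the prenyl group, one more differentiation than 5. Desilylation, oxidation and acidic removal of two MOM ethers follow the coupling.
- Comparison: one bond and no stereocentre in the key step, against two bonds, a ring and the stereocentre in step 8. It is precedented but on a demanding substrate, and is estimated at about fifteen mostly linear steps against ten (seven in the longest line).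

Key step: step 8

Remark: 16 is written as its 2,4-cis isomer; the 2,4-trans epimer with the same 2S centre would serve equally. The phosphoric acid is defined as the enantiomer that favours 2S.

## Route

Step 1
Reactants: 1 2,4,6-trihydroxybenzaldehyde; 2 prenyl bromide (1-bromo-3-methylbut-2-ene)
Product: 3 2,4,6-trihydroxy-3-(3-methylbut-2-en-1-yl)benzaldehyde
Conditions: 2 (0.9 equiv), 10% aq KOH, 0 °C to rt; then 1 M HCl
Reagents that add atoms: none
Why: C-alkylation of a phloroglucinol-type phenoxide in water, where solvation of the oxygens directs the allylic bromide to the ring carbon (SN2 at the primary CH2); the two free ring positions are equivalent and a slight deficit of 2 should limit double prenylation.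

Step 2
Reactants: 3 2,4,6-trihydroxy-3-(3-methylbut-2-en-1-yl)benzaldehyde
Product: 4 2,6-dihydroxy-4-methoxy-3-(3-methylbut-2-en-1-yl)benzaldehyde
Conditions: MeI (1.05 equiv), K2CO3 (1.0 equiv), acetone, rt
Reagents that add atoms: iodomethane, CI
Why: Williamson methylation of the most acidic hydroxyl; the C4 hydroxyl is para to the formyl group and not hydrogen-bonded, whereas both ortho hydroxyls are engaged with the carbonyl, so one equivalent of base and MeI should alkylate O4 selectively.

Step 3
Reactants: 4 2,6-dihydroxy-4-methoxy-3-(3-methylbut-2-en-1-yl)benzaldehyde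
Product: 5 6-(tert-butyldimethylsilyloxy)-2-hydroxy-4-methoxy-3-(3-methylbut-2-en-1-yl)benzaldehyde
Conditions: TBSCl (1.05 equiv), imidazole (2.2 equiv), CH2Cl2, 0 °C
Reagents that add atoms: tert-butyldimethylsilyl chloride, CC(C)(C)[Si](C)(C)Cl
Why: Steric differentiation in phenol silylation; the C6 hydroxyl is flanked by CHO and H, the C2 hydroxyl by CHO and the prenyl chain, so the bulky silyl chloride should take O6, and the remaining hydroxyl is then locked in the carbonyl chelate and resists a second silylation.

Step 4
Reactants: 6 resorcinol; 7 3-methyl-2-butenal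
Product: 9 7-hydroxy-2,2-dimethyl-2H-chromene, via dienone 8 (not isolated)
Conditions: 6 (2 equiv), 7 (1 equiv), pyridine, 140 °C, sealed tube
Reagents that add atoms: none
Why: Pyridine-mediated chromenylation; aldol-type condensation at C4 of resorcinol (ortho to one hydroxyl, para to the other) and dehydration give the o-quinone methide dienone 8, which closes by oxa-6π electrocyclisation, and excess 6 should limit double annulation.

Step 5
Reactants: 9 7-hydroxy-2,2-dimethyl-2H-chromene
Product: 10 7-hydroxy-2,2-dimethyl-2H-chromene-6-carbaldehyde
Conditions: MgCl2 (1.5 equiv), Et3N (3.75 equiv), (CH2O)n (6.75 equiv), MeCN, reflux; then 5% aq citric acid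
Reagents that add atoms: paraformaldehyde (as formaldehyde), C=O
Why: Casnati–Skattebøl ortho-formylation; the magnesium phenoxide delivers formaldehyde to an ortho carbon and a second formaldehyde oxidises the benzylic alkoxide by hydride transfer; of the two ortho carbons, C6 is open while C8 lies between two oxygens, and the non-acidic medium spares the chromene.

Step 6
Reactants: 10 7-hydroxy-2,2-dimethyl-2H-chromene-6-carbaldehyde
Product: 11 7-(tert-butyldimethylsilyloxy)-2,2-dimethyl-2H-chromene-6-carbaldehyde
Conditions: TBSCl (1.3 equiv), imidazole (2.5 equiv), DMF, rt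
Reagents that add atoms: tert-butyldimethylsilyl chloride, CC(C)(C)[Si](C)(C)Cl
Why: Standard imidazole-promoted silylation of a phenol; there is only one hydroxyl, and masking it removes the acidic proton before the ylide step and provides the blocked ring B oxygen needed later.

Step 7
Reactants: 11 7-(tert-butyldimethylsilyloxy)-2,2-dimethyl-2H-chromene-6-carbaldehyde
Product: 12 7-(tert-butyldimethylsilyloxy)-2,2-dimethyl-6-vinyl-2H-chromene
Conditions: Ph3PCH3Br (1.3 equiv), n-BuLi (1.25 equiv), THF, 0 °C; then 11, −78 °C to rt
Reagents that add atoms: methyltriphenylphosphonium bromide, C[P+](c1ccccc1)(c1ccccc1)c1ccccc1.[Br-]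
Why: Wittig methylenation of an aryl aldehyde; the ylide is preformed without excess base so that the aryl silyl ether is not attacked, and no stereochemical issue arises with a terminal alkene.

Step 8
Reactants: 5 6-(tert-butyldimethylsilyloxy)-2-hydroxy-4-methoxy-3-(3-methylbut-2-en-1-yl)benzaldehyde; 12 7-(tert-butyldimethylsilyloxy)-2,2-dimethyl-6-vinyl-2H-chromene; 13 trimethyl orthoformate
Product: 16 (2S,4S)-5-(tert-butyldimethylsilyloxy)-2-[7-(tert-butyldimethylsilyloxy)-2,2-dimethyl-2H-chromen-6-yl]-4,7-dimethoxy-8-(3-methylbut-2-en-1-yl)chromane (2,4-cis 4-methoxyflavan), via dimethyl acetal 14 (not isolated), via 4-methoxy o-quinone methide 15 (not isolated)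
Conditions: 5, 13 (2 equiv), TRIP [3,3'-bis(2,4,6-triisopropylphenyl)-1,1'-binaphthyl-2,2'-diyl hydrogen phosphate] (10 mol %, enantiomer giving (2S)-16), toluene, 0 °C; then 12 (1.5 equiv), 5 Å MS, −30 °C; Et3N quench at −30 °C
Reagents that add atoms: none
Why: Proposed new method: the phosphoric acid first catalyses acetal exchange between 5 and 13 to give 14 and then ionises 14 to the hydrogen-bonded ion pair of the 2-hydroxyaryl oxocarbenium ion, the protonated form of 15, which is the oxadiene O1=C8a–C4a=C4. The closest known reaction types are the achiral acid-mediated (4+2) reaction of salicylaldehyde acetals with styrenes to 4-alkoxy-2-arylchromans and the chiral phosphoric acid catalysed cycloaddition of o-quinone methides from o-hydroxybenzyl alcohols with styrenes; the enantioselective acetal variant with a styrene lacking a free hydroxyl is the unprecedented element. Ring C closes by an inverse-electron-demand hetero-Diels–Alder reaction, a six-membered closure in which the CH2 terminus of the vinyl group bonds to C4 and the benzylic carbon to O1, either concertedly but asynchronously or through a benzylic cation that collapses onto the phenol oxygen inside the ion pair. C2 is controlled by the chiral phosphate, which holds the cation through the O1–H hydrogen bond and a contact to C4–H so that its 3,3'-aryl groups shield one face and the styrene aryl group lies endo on the open face; the choice of catalyst antipode fixes the 2S sense. C4 follows from the methide geometry and the endo or exo orientation and is of no consequence because it is oxidised later, provided that both C4 epimers carry the same C2 configuration, which is to be checked on the separated epimers. Regiochemistry is secured by the polarisation of the 2,4-dioxygenated styrene (nucleophilic CH2, cation-stabilising benzylic carbon), site selectivity by the terminal vinyl group being far less hindered than the chromene alkene beside the quaternary carbon and the non-conjugated trisubstituted prenyl alkene, and the identity of O1 by the silyl ether on the other ortho oxygen of 5. The silyl ether on ring B keeps that oxygen from capturing C4 in a bridged ether, and low temperature with a base quench limits re-ionisation at C4 or C2.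

Step 9
Reactants: 16 (2S,4S)-5-(tert-butyldimethylsilyloxy)-2-[7-(tert-butyldimethylsilyloxy)-2,2-dimethyl-2H-chromen-6-yl]-4,7-dimethoxy-8-(3-methylbut-2-en-1-yl)chromane
Product: 18 (2S)-5-(tert-butyldimethylsilyloxy)-2-[7-(tert-butyldimethylsilyloxy)-2,2-dimethyl-2H-chromen-6-yl]-7-methoxy-8-(3-methylbut-2-en-1-yl)chroman-4-one, via hemiketal 17 (not isolated)
Conditions: DDQ (1.5 equiv), CH2Cl2–pH 7 phosphate buffer (10:1), 0 °C to rt
Reagents that add atoms: water, O
Why: DDQ oxidation of an electron-rich benzylic methyl ether to a carbonyl group; hydride is taken from C4–H, the position best able to carry positive charge (α-methoxy and conjugated with the trioxygenated ring A), water adds to the oxocarbenium ion to give 17, and loss of methanol gives the ketone, so both C4 epimers converge while C2 is untouched in the buffered medium.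

Step 10
Reactants: 18 (2S)-5-(tert-butyldimethylsilyloxy)-2-[7-(tert-butyldimethylsilyloxy)-2,2-dimethyl-2H-chromen-6-yl]-7-methoxy-8-(3-methylbut-2-en-1-yl)chroman-4-one
Product: 19 maackiaflavanone A, (2S)-5-hydroxy-2-(7-hydroxy-2,2-dimethyl-2H-chromen-6-yl)-7-methoxy-8-(3-methylbut-2-en-1-yl)chroman-4-one
Conditions: TBAF (2.5 equiv), AcOH (3 equiv), THF, 0 °C
Reagents that add atoms: none
Why: Fluoride-mediated cleavage of both aryl silyl ethers; acetic acid keeps the medium non-basic so that the flavanone cannot open to the chalcone, C2 is retained, and the prenyl and chromene alkenes are not exposed to acid strong enough to cyclise or hydrate them.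

## Compound list

1 | 2,4,6-trihydroxybenzaldehyde | O=Cc1c(O)cc(O)cc1O | starting material
2 | prenyl bromide (1-bromo-3-methylbut-2-ene) | CC(C)=CCBr | starting material
3 | 2,4,6-trihydroxy-3-(3-methylbut-2-en-1-yl)benzaldehyde | O=Cc1c(O)cc(O)c(CC=C(C)C)c1O | intermediate
4 | 2,6-dihydroxy-4-methoxy-3-(3-methylbut-2-en-1-yl)benzaldehyde | O=Cc1c(O)cc(OC)c(CC=C(C)C)c1O | intermediate
5 | 6-(tert-butyldimethylsilyloxy)-2-hydroxy-4-methoxy-3-(3-methylbut-2-en-1-yl)benzaldehyde | O=Cc1c(O)c(CC=C(C)C)c(OC)cc1O[Si](C)(C)C(C)(C)C | intermediate
6 | resorcinol | Oc1cccc(O)c1 | starting material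
7 | 3-methyl-2-butenal | CC(C)=CC=O | starting material
8 | 3-hydroxy-6-(3-methylbut-2-en-1-ylidene)cyclohexa-2,4-dien-1-one (formed in the flask, not isolated; exocyclic geometry not assigned) | CC(C)=CC=C1C=CC(O)=CC1=O | intermediate
9 | 7-hydroxy-2,2-dimethyl-2H-chromene | CC1(C)C=Cc2ccc(O)cc2O1 | intermediate
10 | 7-hydroxy-2,2-dimethyl-2H-chromene-6-carbaldehyde | CC1(C)C=Cc2cc(C=O)c(O)cc2O1 | intermediate
11 | 7-(tert-butyldimethylsilyloxy)-2,2-dimethyl-2H-chromene-6-carbaldehyde | CC1(C)C=Cc2cc(C=O)c(O[Si](C)(C)C(C)(C)C)cc2O1 | intermediate
12 | 7-(tert-butyldimethylsilyloxy)-2,2-dimethyl-6-vinyl-2H-chromene | C=Cc1cc2c(cc1O[Si](C)(C)C(C)(C)C)OC(C)(C)C=C2 | intermediate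
13 | trimethyl orthoformate | COC(OC)OC | starting material
14 | dimethyl acetal of 5, 3-(tert-butyldimethylsilyloxy)-2-(dimethoxymethyl)-5-methoxy-6-(3-methylbut-2-en-1-yl)phenol (formed in the flask, not isolated) | COC(OC)c1c(O)c(CC=C(C)C)c(OC)cc1O[Si](C)(C)C(C)(C)C | intermediate
15 | 4-methoxy o-quinone methide, 5-(tert-butyldimethylsilyloxy)-3-methoxy-6-(methoxymethylidene)-2-(3-methylbut-2-en-1-yl)cyclohexa-2,4-dien-1-one (formed in the flask, not isolated; exocyclic geometry not assigned) | COC=C1C(=O)C(CC=C(C)C)=C(OC)C=C1O[Si](C)(C)C(C)(C)C | intermediate
16 | (2S,4S)-5-(tert-butyldimethylsilyloxy)-2-[7-(tert-butyldimethylsilyloxy)-2,2-dimethyl-2H-chromen-6-yl]-4,7-dimethoxy-8-(3-methylbut-2-en-1-yl)chromane (2,4-cis 4-methoxyflavan) | COc1cc(O[Si](C)(C)C(C)(C)C)c2c(c1CC=C(C)C)O[C@H](c1cc3c(cc1O[Si](C)(C)C(C)(C)C)OC(C)(C)C=C3)C[C@@H]2OC | intermediate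
17 | (2S)-4-hydroxy-4-methoxy hemiketal of 18 (formed in the flask, not isolated; C4 not assigned) | COc1cc(O[Si](C)(C)C(C)(C)C)c2c(c1CC=C(C)C)O[C@H](c1cc3c(cc1O[Si](C)(C)C(C)(C)C)OC(C)(C)C=C3)CC2(O)OC | intermediate
18 | (2S)-5-(tert-butyldimethylsilyloxy)-2-[7-(tert-butyldimethylsilyloxy)-2,2-dimethyl-2H-chromen-6-yl]-7-methoxy-8-(3-methylbut-2-en-1-yl)chroman-4-one | COc1cc(O[Si](C)(C)C(C)(C)C)c2c(c1CC=C(C)C)O[C@H](c1cc3c(cc1O[Si](C)(C)C(C)(C)C)OC(C)(C)C=C3)CC2=O | intermediate
19 | maackiaflavanone A, (2S)-5-hydroxy-2-(7-hydroxy-2,2-dimethyl-2H-chromen-6-yl)-7-methoxy-8-(3-methylbut-2-en-1-yl)chroman-4-one | COc1cc(O)c2c(c1CC=C(C)C)O[C@H](c1cc3c(cc1O)OC(C)(C)C=C3)CC2=O | target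

## Step count and least certain steps

Total: 10 steps. Longest linear sequence: 7 steps (steps 4, 5, 6, 7, 8, 9, 10); the aldehyde branch (steps 1–3) joins at step 8.

Step 8 (key step, proposed new method).
- What may go wrong: poor facial discrimination at C2, because the silylated styrene offers the phosphate no hydrogen-bond donor. The catalyst may also control C4 but not the relative configuration, so that the two C4 epimers carry opposite C2 centres. Acid-mediated re-ionisation at C4 or C2 can cause loss of methanol or scrambling of C2. Acetal formation from the strongly chelated, electron-rich aldehyde may be sluggish.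
- Fallback with known chemistry: from 5, 12 and 13 the cycloaddition is run with an achiral Brønsted acid (diphenyl phosphate, toluene, −20 °C), the established acid-mediated acetal–styrene (4+2) reaction, to give the racemic 4-methoxyflavan F1. Oxidation under the conditions of step 9 gives the racemic bis-silyl flavanone F2. Kinetic resolution of F2 by Noyori-type asymmetric transfer hydrogenation (RuCl(p-cymene)[(R,R)-TsDPEN] or its antipode, whichever consumes the 2R ketone, HCO2H/Et3N) should reduce the 2R enantiomer to the cis-flavan-4-ol F3 and leave the 2S ketone. The route is rejoined at 18, at the cost of half the material.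

Step 9.
- What may go wrong: competing hydride abstraction at C2–H or at the benzylic, allylic CH2 of the prenyl chain, and over-oxidation through the C3–C4 enol ether to the flavone with loss of the stereocentre.
- Fallback: from 16 the methoxy group is exchanged for hydroxyl by mild acid solvolysis (PPTS, THF–H2O, 40 °C) through the ring A stabilised C4 cation, giving the (2S)-flavan-4-ol F4 as a mixture of C4 epimers. F4 is oxidised with Dess–Martin periodinane/NaHCO3 in CH2Cl2 and the route is rejoined at 18.

Step 3.
- What may go wrong: silylation at the hydroxyl beside the prenyl chain, or incomplete discrimination between the two ortho hydroxyls. This would transfer into the 6-prenyl series at step 8.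
- Fallback: from 1, methylation of the para hydroxyl (MeI, K2CO3, acetone) gives 2,6-dihydroxy-4-methoxybenzaldehyde F5. Its two hydroxyls are equivalent, so monosilylation (TBSCl, imidazole) can give only the silyl ether F6. Tsuji–Trost O-alkylation of the remaining hydroxyl with tert-butyl 2-methylbut-3-en-2-yl carbonate and Pd(PPh3)4 in THF gives the 1,1-dimethylallyl ether F7. Aromatic Claisen rearrangement (toluene, 110 °C) transfers the allyl unit, transposed to a prenyl group, to the only free ortho carbon. The route is rejoined at 5 with the prenyl chain necessarily beside the free hydroxyl; this also bypasses the modest C-prenylation of step 1.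

Step 4.
- What may go wrong: condensation at C2 of resorcinol leading to the 5-hydroxy isomer, double annulation, and thermal self-condensation of the enal.
- Fallback: from 6, Friedel–Crafts acylation and oxa-Michael closure with 3-methylbut-2-enoic acid in MeSO3H/P2O5 at 70 °C gives 7-hydroxy-2,2-dimethylchroman-4-one F8. NaBH4 in MeOH gives 7-hydroxy-2,2-dimethylchroman-4-ol F9. Acid-catalysed dehydration (TsOH, toluene, 80 °C) rejoins the route at 9.

## Further compounds

F1 | step 8 | racemic 5-(tert-butyldimethylsilyloxy)-2-[7-(tert-butyldimethylsilyloxy)-2,2-dimethyl-2H-chromen-6-yl]-4,7-dimethoxy-8-(3-methylbut-2-en-1-yl)chromane (racemate, C4 epimers) | COc1cc(O[Si](C)(C)C(C)(C)C)c2c(c1CC=C(C)C)OC(c1cc3c(cc1O[Si](C)(C)C(C)(C)C)OC(C)(C)C=C3)CC2OC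
F2 | step 8 | racemic 5-(tert-butyldimethylsilyloxy)-2-[7-(tert-butyldimethylsilyloxy)-2,2-dimethyl-2H-chromen-6-yl]-7-methoxy-8-(3-methylbut-2-en-1-yl)chroman-4-one | COc1cc(O[Si](C)(C)C(C)(C)C)c2c(c1CC=C(C)C)OC(c1cc3c(cc1O[Si](C)(C)C(C)(C)C)OC(C)(C)C=C3)CC2=O
F3 | step 8 | (2R,4R)-5-(tert-butyldimethylsilyloxy)-2-[7-(tert-butyldimethylsilyloxy)-2,2-dimethyl-2H-chromen-6-yl]-7-methoxy-8-(3-methylbut-2-en-1-yl)chroman-4-ol (2,4-cis) | COc1cc(O[Si](C)(C)C(C)(C)C)c2c(c1CC=C(C)C)O[C@@H](c1cc3c(cc1O[Si](C)(C)C(C)(C)C)OC(C)(C)C=C3)C[C@H]2O
F4 | step 9 | (2S)-5-(tert-butyldimethylsilyloxy)-2-[7-(tert-butyldimethylsilyloxy)-2,2-dimethyl-2H-chromen-6-yl]-7-methoxy-8-(3-methylbut-2-en-1-yl)chroman-4-ol (C4 epimers) | COc1cc(O[Si](C)(C)C(C)(C)C)c2c(c1CC=C(C)C)O[C@H](c1cc3c(cc1O[Si](C)(C)C(C)(C)C)OC(C)(C)C=C3)CC2O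
F5 | step 3 | 2,6-dihydroxy-4-methoxybenzaldehyde | COc1cc(O)c(C=O)c(O)c1
F6 | step 3 | 2-(tert-butyldimethylsilyloxy)-6-hydroxy-4-methoxybenzaldehyde | COc1cc(O)c(C=O)c(O[Si](C)(C)C(C)(C)C)c1
F7 | step 3 | 2-(tert-butyldimethylsilyloxy)-4-methoxy-6-[(2-methylbut-3-en-2-yl)oxy]benzaldehyde | COc1cc(OC(C)(C)C=C)c(C=O)c(O[Si](C)(C)C(C)(C)C)c1
F8 | step 4 | 7-hydroxy-2,2-dimethylchroman-4-one | CC1(C)CC(=O)c2ccc(O)cc2O1
F9 | step 4 | 7-hydroxy-2,2-dimethylchroman-4-ol (racemic) | CC1(C)CC(O)c2ccc(O)cc2O1
A1 | alternative 1 | 2-[(2S)-2-[7-(methoxymethoxy)-2,2-dimethyl-2H-chromen-6-yl]-4-oxo-3,4-dihydro-2H-pyran-6-yl]-5-methylhex-4-enoyl chloride (α-carbon not assigned) | CC(C)=CCC(C(Cl)=O)C1=CC(=O)C[C@@H](c2cc3c(cc2OCOC)OC(C)(C)C=C3)O1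
A2 | alternative 1 | vinylketene from A1, 2-[(2S)-2-[7-(methoxymethoxy)-2,2-dimethyl-2H-chromen-6-yl]-4-oxo-3,4-dihydro-2H-pyran-6-yl]-5-methylhexa-1,4-dien-1-one | CC(C)=CCC(=C=O)C1=CC(=O)C[C@@H](c2cc3c(cc2OCOC)OC(C)(C)C=C3)O1
A3 | alternative 1 | methoxyacetylene | COC#C
A4 | alternative 1 | (2S)-maackiaflavanone A 2'-O-methoxymethyl ether | COc1cc(O)c2c(c1CC=C(C)C)O[C@H](c1cc3c(cc1OCOC)OC(C)(C)C=C3)CC2=O
A5 | alternative 2 | 2-iodo-5-methoxy-3-(methoxymethoxy)-6-(3-methylbut-2-en-1-yl)phenol | COCOc1cc(OC)c(CC=C(C)C)c(O)c1I
A6 | alternative 2 | carbon monoxide | [C-]#[O+]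
A7 | alternative 2 | 6-ethynyl-7-(methoxymethoxy)-2,2-dimethyl-2H-chromene | C#Cc1cc2c(cc1OCOC)OC(C)(C)C=C2
A8 | alternative 2 | 7-methoxy-5-(methoxymethoxy)-2-[7-(methoxymethoxy)-2,2-dimethyl-2H-chromen-6-yl]-8-(3-methylbut-2-en-1-yl)-4H-chromen-4-one | COc1cc(OCOC)c2c(c1CC=C(C)C)OC(c1cc3c(cc1OCOC)OC(C)(C)C=C3)=CC2=O
A9 | alternative 3 | 2-[(3S)-1-(tert-butyldimethylsilyloxy)-3-hydroxy-3-[7-(methoxymethoxy)-2,2-dimethyl-2H-chromen-6-yl]propyl]-5-methoxy-3-(methoxymethoxy)-6-(3-methylbut-2-en-1-yl)phenyl trifluoromethanesulfonate (C1 of the propyl chain not assigned) | COc1cc(OCOC)c(C(O[Si](C)(C)C(C)(C)C)C[C@H](O)c2cc3c(cc2OCOC)OC(C)(C)C=C3)c(OS(=O)(=O)C(F)(F)F)c1CC=C(C)C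
A10 | alternative 3 | (2S)-4-(tert-butyldimethylsilyloxy)-7-methoxy-5-(methoxymethoxy)-2-[7-(methoxymethoxy)-2,2-dimethyl-2H-chromen-6-yl]-8-(3-methylbut-2-en-1-yl)chromane (C4 epimers) | COc1cc(OCOC)c2c(c1CC=C(C)C)O[C@H](c1cc3c(cc1OCOC)OC(C)(C)C=C3)CC2O[Si](C)(C)C(C)(C)C
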